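The route rests on one reading of the target. The chain phenol O – C2-methyl carbon – C2 links the arene (ring A) to the cyclopentane (ring B), and it is treated as an O–CH2 tether. Ring A, C1, C2, C3, C5, both methyl groups and the bromomethylene carbon then all sit in one acyclic precursor, a 2-isopropenylaryl butynyl ether. An intramolecular, enantioselective Pauson–Khand reaction with CO (which becomes C4) forms C1–C2, C3–C4 and C4–C5 in one operation. It closes ring B and a temporary pyran (ring C) and sets quaternary C1. Ring C is opened reductively while its O–CH2 bond is still allylic. C1 then relays its configuration to C4 and C2.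

Key step: step 4

Numbering: ring B atoms are C1 (quaternary), C2 (CH–CH3), C3 (C=CHBr), C4 and C5, as in the target. The "methyl face" is the face of ring B that carries the C1 methyl group; the "aryl face" is the other one.
Structure check: the target is (1R,2R,3E). Aryl and C2-methyl are cis, the vinylic Br lies on the C4 side, and the aryl Br is para to OH. The (R) centre of the Pauson–Khand product has the same spatial sense as C1 of the target.
Assumption: (R)-BINAP is taken to give the (R)-configured Pauson–Khand product; if the sense is the opposite, (S)-BINAP is used and nothing else changes.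

Step 1
Reactants: 1 but-2-yne-1,4-diol
Product: 2 4-[(tert-butyldimethylsilyl)oxy]but-2-yn-1-ol
Conditions: TBSCl (1 equiv), imidazole, 1 (3 equiv), DMF, 0 °C to rt
Reagents that add atoms: tert-butyldimethylsilyl chloride, CC(C)(C)[Si](C)(C)Cl
Why: Statistical monosilylation (silyl ether formation) of a symmetrical diol, in which the excess of water-soluble 1 suppresses the bis-ether and is washed out.

Step 2
Reactants: 2 4-[(tert-butyldimethylsilyl)oxy]but-2-yn-1-ol; 3 2'-hydroxy-4'-methylacetophenone
Product: 4 1-[2-({4-[(tert-butyldimethylsilyl)oxy]but-2-yn-1-yl}oxy)-4-methylphenyl]ethan-1-one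
Conditions: PPh3, DIAD, THF, 0 °C to rt
Reagents that add atoms: none
Why: Mitsunobu etherification of a primary propargylic alcohol with an acidic phenol builds the aryl–O–CH2 tether under neutral conditions, and doing so at the ketone stage avoids handling the acid-sensitive, self-condensing 2-isopropenylphenol.

Step 3
Reactants: 4 1-[2-({4-[(tert-butyldimethylsilyl)oxy]but-2-yn-1-yl}oxy)-4-methylphenyl]ethan-1-one
Product: 5 1-{4-[(tert-butyldimethylsilyl)oxy]but-2-ynyloxy}-2-isopropenyl-5-methylbenzene
Conditions: Ph3PCH3Br, KOtBu, THF, 0 °C to rt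
Reagents that add atoms: methyltriphenylphosphonium bromide, C[P+](c1ccccc1)(c1ccccc1)c1ccccc1.[Br-]
Why: Wittig methylenation of an aryl methyl ketone installs the 1,1-disubstituted alkene without acid, so the propargylic ethers and the silyl ether are left untouched.

Step 4
Reactants: 5 1-{4-[(tert-butyldimethylsilyl)oxy]but-2-ynyloxy}-2-isopropenyl-5-methylbenzene; 6 carbon monoxide
Product: 7 (9bR)-3-{[(tert-butyldimethylsilyl)oxy]methyl}-7,9b-dimethyl-1,9b-dihydrocyclopenta[c]chromen-2(4H)-one
Conditions: [Rh(CO)2Cl]2 (5 mol %), (R)-BINAP (11 mol %), AgOSO2CF3 (12 mol %), CO (1 atm), THF, 90 °C, sealed vessel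
Reagents that add atoms: carbon monoxide (6), [C-]#[O+]
Why: Proposed new method: the cationic BINAP complex of monovalent rhodium binds the alkyne and the isopropenyl group together and couples them oxidatively, so that C1–C2 forms while the metal becomes σ-bonded to vinylic C3 and to C5H2; migratory insertion of CO supplies C4 and reductive elimination releases enone 7. The closest known reactions are the rhodium/BINAP-catalysed asymmetric Pauson–Khand reaction of 1,6-enynes (1,1-disubstituted alkenes included) and the racemic Co2(CO)8-mediated Pauson–Khand reaction of 2-(propargyloxy)styrenes, and the new element is their combination on an arene-bridged 1,7-enyne. Ring C closes in the C–C coupling event as a 6-exo closure at both π bonds (C3 and C5 stay outside it), and ring B closes as the five-membered (2+2+1) ring through C3–C4 and C4–C5. The single new stereocentre, quaternary C1, is fixed in the oxidative coupling by the alkene face that the axially chiral bisphosphine leaves accessible. Only enantiofacial selectivity has to be won, because the tether dictates which carbons meet, and the flat ortho-disubstituted arene holds both π systems close enough to offset the entropic handicap of a 1,7-enyne. Since C1 bears no hydrogen, the rhodacycle has no β-hydride exit to cycloisomerised dienes, which leaves carbonylation as the productive path.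

Step 5
Reactants: 7 (9bR)-3-{[(tert-butyldimethylsilyl)oxy]methyl}-7,9b-dimethyl-1,9b-dihydrocyclopenta[c]chromen-2(4H)-one
Product: 9 (4R)-2-{[(tert-butyldimethylsilyl)oxy]methyl}-4-(2-hydroxy-4-methylphenyl)-4-methyl-3-methylidenecyclopentan-1-one (epimers at ring-B C3; used crude), via dilithium dienolate phenolate 8 (not isolated)
Conditions: Li (2.1 equiv), NH3(l)/THF, −78 °C; solid NH4Cl
Reagents that add atoms: none
Why: Dissolving-metal reduction of an enone with a leaving group on its γ-carbon: two electrons place carbanion character on C2, aryloxide is expelled from the neighbouring CH2 (reductive β-elimination), dienolate 8 resists further reduction, and kinetic α-protonation gives 9; the cleavage is done here because the O–CH2 bond is activated only while it is allylic and vinylogous to the ketone.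

Step 6
Reactants: 9 (4R)-2-{[(tert-butyldimethylsilyl)oxy]methyl}-4-(2-hydroxy-4-methylphenyl)-4-methyl-3-methylidenecyclopentan-1-one
Product: 11 2-[(1R)-3-{[(tert-butyldimethylsilyl)oxy]methyl}-1,2-dimethyl-4-oxocyclopent-2-en-1-yl]-5-methylphenyl acetate, via β,γ-enone acetate 10 (not isolated)
Conditions: Ac2O (1.1 equiv), Et3N, DMAP (cat.), CH2Cl2, 0 °C; then DBU (0.3 equiv), rt
Reagents that add atoms: acetic anhydride, CC(=O)OC(C)=O
Why: Phenol acetylation followed by base-mediated conjugation of the β,γ-enone, in which γ-protonation turns the exocyclic CH2 (the former tether carbon) into the C2 methyl group; masking the phenol first prevents oxa-Michael closure onto C2, and the strongly stabilised dienolate should reprotonate faster than it loses silyloxide.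

Step 7
Reactants: 11 2-[(1R)-3-{[(tert-butyldimethylsilyl)oxy]methyl}-1,2-dimethyl-4-oxocyclopent-2-en-1-yl]-5-methylphenyl acetate
Product: 12 2-[(1R,4S)-3-{[(tert-butyldimethylsilyl)oxy]methyl}-4-hydroxy-1,2-dimethylcyclopent-2-en-1-yl]-5-methylphenyl acetate (OH on the aryl face)
Conditions: (R)-Me-CBS oxazaborolidine (0.3 equiv), BH3·THF (1.2 equiv), THF, −20 °C; MeOH, then aqueous work-up
Reagents that add atoms: none
Why: Corey–Bakshi–Shibata reduction with substituted alkenyl C3 as the large group and C5H2 as the small one, so the (R)-catalyst should deliver hydride to the methyl face, which is also the face the bulkier aryl group leaves open (matched case), and this sets C4 as (S).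

Step 8
Reactants: 12 2-[(1R,4S)-3-{[(tert-butyldimethylsilyl)oxy]methyl}-4-hydroxy-1,2-dimethylcyclopent-2-en-1-yl]-5-methylphenyl acetate
Product: 15 2-[(1R,2R)-3-{[(tert-butyldimethylsilyl)oxy]methyl}-1,2-dimethylcyclopent-3-en-1-yl]-5-methylphenyl acetate (C2–H on the methyl face, C2–CH3 cis to aryl), via sulfonylhydrazone adduct 13 (not isolated), via allylic diazene 14 (not isolated)
Conditions: N-isopropylidene-N'-(2-nitrobenzenesulfonyl)hydrazine (IPNBSH), PPh3, DEAD, THF, 0 °C to rt; then CF3CH2OH–H2O (1:1), rt
Reagents that add atoms: none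
Why: Mitsunobu displacement inverts C4 and puts nitrogen on the methyl face, hydrolysis and loss of sulfinate unmask diazene 14, and its concerted retro-ene loss of N2 (allylic diazene rearrangement) passes hydrogen suprafacially to C2 on that same face, which sets C2, removes the C4 oxygen and moves the alkene to C3=C4.

Step 9
Reactants: 15 2-[(1R,2R)-3-{[(tert-butyldimethylsilyl)oxy]methyl}-1,2-dimethylcyclopent-3-en-1-yl]-5-methylphenyl acetate
Product: 16 2-[(1R,2R)-3-(hydroxymethyl)-1,2-dimethylcyclopent-3-en-1-yl]-5-methylphenyl acetate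
Conditions: HF·pyridine, pyridine/THF, 0 °C to rt
Reagents that add atoms: none
Why: Fluoride-mediated desilylation under buffered, weakly acidic conditions, chosen because basic fluoride sources would also cleave the aryl acetate.

Step 10
Reactants: 16 2-[(1R,2R)-3-(hydroxymethyl)-1,2-dimethylcyclopent-3-en-1-yl]-5-methylphenyl acetate
Product: 18 2-[(1R,2S)-3-formyl-1,2-dimethylcyclopentyl]-5-methylphenyl acetate (C3 epimers; same spatial arrangement at C2), via enol 17 (not isolated)
Conditions: [Ir(cod)(PCy3)(py)][B(C6H3-3,5-(CF3)2)4] (5 mol %), brief H2 activation then degassing, THF, rt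
Reagents that add atoms: none
Why: Iridium-hydride-catalysed redox isomerisation of a primary allylic alcohol (insertion, β-hydride elimination toward the carbinol carbon, tautomerisation of 17) gives the saturated aldehyde; both C3 epimers are usable because C3 becomes sp2 again, and C2 is not acidic.

Step 11
Reactants: 18 2-[(1R,2S)-3-formyl-1,2-dimethylcyclopentyl]-5-methylphenyl acetate
Product: 19 2-[(1R,2S)-3-(dibromomethyl)-1,2-dimethylcyclopentyl]-5-methylphenyl acetate (C3 epimers)
Conditions: P(OPh)3, Br2, CH2Cl2, −60 °C; then 18, Et3N (buffer), −60 °C to rt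
Reagents that add atoms: bromine (delivered as (PhO)3PBr2), BrBr
Why: Deoxygenative gem-dibromination of an aldehyde with preformed triphenyl phosphite dibromide, which contains no free bromine and is mild enough for the aryl acetate.

Step 12
Reactants: 19 2-[(1R,2S)-3-(dibromomethyl)-1,2-dimethylcyclopentyl]-5-methylphenyl acetate
Product: 21 2-[(1R,2R,3E)-3-(bromomethylidene)-1,2-dimethylcyclopentyl]-5-methylphenol, via potassium phenolate 20 (not isolated)
Conditions: KOtBu (3 equiv), THF, 0 °C to rt; 1 M HCl
Reagents that add atoms: none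
Why: Dehydrobromination of a 1,1-dibromide (E2), in which C3–H is the only β-hydrogen so the regiochemistry is unambiguous; in the anti-periplanar arrangement the bromine that stays should lie over C4H2 rather than against substituted C2 (allylic 1,3-strain), which favours the E alkene, and tert-butoxide removes the acetate in the same flask.

Step 13
Reactants: 21 2-[(1R,2R,3E)-3-(bromomethylidene)-1,2-dimethylcyclopentyl]-5-methylphenol
Product: 22 4-bromo-2-[(1R,2R,3E)-3-(bromomethylidene)-1,2-dimethylcyclopentyl]-5-methylphenol
Conditions: NBS (1.0 equiv), MeCN, −20 to 0 °C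
Reagents that add atoms: N-bromosuccinimide, O=C1CCC(=O)N1Br
Why: Electrophilic aromatic bromination of a free phenol goes to the open para position (the only free ortho site is squeezed between OH and CH3), while the bromoalkene is too electron-poor to compete for one equivalent of reagent.

Compound list
1 | but-2-yne-1,4-diol | OCC#CCO | starting material
2 | 4-[(tert-butyldimethylsilyl)oxy]but-2-yn-1-ol | OCC#CCO[Si](C)(C)C(C)(C)C | intermediate
3 | 2'-hydroxy-4'-methylacetophenone | CC(=O)c1ccc(C)cc1O | starting material
4 | aryl butynyl ether ketone | CC(=O)c1ccc(C)cc1OCC#CCO[Si](C)(C)C(C)(C)C | intermediate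
5 | 1-{4-[(tert-butyldimethylsilyl)oxy]but-2-ynyloxy}-2-isopropenyl-5-methylbenzene | C=C(C)c1ccc(C)cc1OCC#CCO[Si](C)(C)C(C)(C)C | intermediate
6 | carbon monoxide | [C-]#[O+] | starting material
7 | (9bR)-cyclopenta[c]chromen-2-one, Pauson–Khand product | Cc1ccc2c(c1)OCC1=C(CO[Si](C)(C)C(C)(C)C)C(=O)C[C@@]21C | intermediate
8 | dilithium dienolate phenolate | [Li+].[Li+].Cc1ccc([C@]2(C)CC([O-])=C(CO[Si](C)(C)C(C)(C)C)C2=C)c([O-])c1 | intermediate
9 | ring-opened phenol, β,γ-enone with C2=CH2 | Cc1ccc([C@]2(C)CC(=O)C(CO[Si](C)(C)C(C)(C)C)C2=C)c(O)c1 | intermediate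
10 | β,γ-enone aryl acetate | Cc1ccc([C@]2(C)CC(=O)C(CO[Si](C)(C)C(C)(C)C)C2=C)c(OC(C)=O)c1 | intermediate
11 | conjugated enone aryl acetate, C2–CH3 | Cc1ccc([C@]2(C)CC(=O)C(CO[Si](C)(C)C(C)(C)C)=C2C)c(OC(C)=O)c1 | intermediate
12 | (1R,4S)-allylic alcohol | Cc1ccc([C@]2(C)C[C@H](O)C(CO[Si](C)(C)C(C)(C)C)=C2C)c(OC(C)=O)c1 | intermediate
13 | (1R,4R)-N-allyl-N-sulfonylhydrazone adduct | Cc1ccc([C@]2(C)C[C@@H](N(N=C(C)C)S(=O)(=O)c3ccccc3[N+](=O)[O-])C(CO[Si](C)(C)C(C)(C)C)=C2C)c(OC(C)=O)c1 | intermediate
14 | (1R,4R)-allylic diazene | Cc1ccc([C@]2(C)C[C@@H](N=N)C(CO[Si](C)(C)C(C)(C)C)=C2C)c(OC(C)=O)c1 | intermediate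
15 | (1R,2R)-cyclopent-3-ene silyl ether | Cc1ccc([C@]2(C)CC=C(CO[Si](C)(C)C(C)(C)C)[C@@H]2C)c(OC(C)=O)c1 | intermediate
16 | (1R,2R)-primary allylic alcohol | Cc1ccc([C@]2(C)CC=C(CO)[C@@H]2C)c(OC(C)=O)c1 | intermediate
17 | exocyclic enol | Cc1ccc([C@]2(C)CCC(=CO)[C@@H]2C)c(OC(C)=O)c1 | intermediate
18 | (1R,2S)-3-formylcyclopentane, C3 epimers | Cc1ccc([C@]2(C)CCC(C=O)[C@@H]2C)c(OC(C)=O)c1 | intermediate
19 | (1R,2S)-3-(dibromomethyl)cyclopentane, C3 epimers | Cc1ccc([C@]2(C)CCC(C(Br)Br)[C@@H]2C)c(OC(C)=O)c1 | intermediate
20 | potassium phenolate of 21 | [K+].Cc1ccc([C@]2(C)CC/C(=C\Br)[C@@H]2C)c([O-])c1 | intermediate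
21 | 2-[(1R,2R,3E)-3-(bromomethylidene)-1,2-dimethylcyclopentyl]-5-methylphenol | Cc1ccc([C@]2(C)CC/C(=C\Br)[C@@H]2C)c(O)c1 | intermediate
22 | 4-bromo-2-[(1R,2R,3E)-3-(bromomethylidene)-1,2-dimethylcyclopentyl]-5-methylphenol | Cc1cc(O)c([C@]2(C)CC/C(=C\Br)[C@@H]2C)cc1Br | target

Total step count: 13. Longest linear sequence: 13 (1 to 22; 3 enters at step 2 and 6 at step 4).

Stereocontrol: C1 is set in step 4. C4 (step 7) is a relay centre that is consumed in step 8, where C2 is set. The alkene geometry is set in step 12. None of these positions is acidic or ionisable in the later steps.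

Steps most likely to fail

Step 4. The oxidative coupling of the 1,7-enyne on rhodium may be sluggish, or the two faces of the isopropenyl group may be poorly distinguished. The fallback uses known chemistry, sets out from 5 and returns at 7.
- Co2(CO)8 (CH2Cl2, rt) gives the hexacarbonyldicobalt alkyne complex F1.
- F1 is heated under CO (toluene, 4 Å sieves, 80 °C) in the stoichiometric Pauson–Khand cyclisation established for 2-(propargyloxy)styrenes, which gives the racemic enone F2.
- Reagent-controlled CBS reduction of F2 ((R)-Me-CBS, BH3·THF) turns the two enantiomers into diastereomers. These are the (4S)-alcohol of the (R)-series F3 and the (4S)-alcohol of the (S)-series F4, and they are separated by chromatography.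
- MnO2 oxidation of F3 gives 7.

Step 8. The activated C4 alcohol may eliminate toward a cyclopentadiene, or it may ionise and lose the clean inversion on which C2 depends. The fallback sets out from 12 and returns at 15.
- Formylation of 12 (HCO2H/Ac2O, pyridine) gives the allylic formate F5.
- Pd(OAc)2/PBu3 (THF, rt to 40 °C) generates zerovalent palladium, which ionises F5 anti to the formate and so sits on the methyl face.
- Decarboxylation leaves a palladium hydride. It is transferred from the metal-bearing face to the more substituted allyl terminus C2 (stereospecific palladium–formate allylic hydrogenolysis), which gives 15.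

Step 12. The two elimination rotamers may be poorly distinguished, which would give an E/Z mixture that is hard to separate. The fallback sets out from 16 and returns at 21.
- A second IPNBSH Mitsunobu/allylic diazene rearrangement on 16 moves the alkene out of the ring and gives the exocyclic methylene acetate F6.
- Dehydrogenative borylation (trans-[RhCl(CO)(PPh3)2], B2pin2, toluene–MeCN, 80 °C), known for methylenecycloalkanes, keeps the exocyclic carbon. It should place the bulky boryl group on the C4 side and give the (E)-alkenylboronate F7.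
- Bromodeboronation with retention (CuBr2, aqueous MeOH) gives the bromoalkene acetate F8.
- K2CO3/MeOH cleaves the acetate of F8 to give 21.

Further compounds
F1 | step 4 | hexacarbonyldicobalt complex of the alkyne of 5 | C=C(C)c1ccc(C)cc1OCC12[Co]3(=C=O)(=C=O)(=C=O)[Co]1(=C=O)(=C=O)(=C=O)C23CO[Si](C)(C)C(C)(C)C
F2 | step 4 | racemic Pauson–Khand enone | Cc1ccc2c(c1)OCC1=C(CO[Si](C)(C)C(C)(C)C)C(=O)CC21C
F3 | step 4 | (4S)-allylic alcohol from the (R)-enone, OH on the aryl face | Cc1ccc2c(c1)OCC1=C(CO[Si](C)(C)C(C)(C)C)[C@@H](O)C[C@@]21C
F4 | step 4 | (4S)-allylic alcohol from the (S)-enone, OH on the methyl face | Cc1ccc2c(c1)OCC1=C(CO[Si](C)(C)C(C)(C)C)[C@@H](O)C[C@]21C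
F5 | step 8 | (1R,4S)-allylic formate of 12 | Cc1ccc([C@]2(C)C[C@H](OC=O)C(CO[Si](C)(C)C(C)(C)C)=C2C)c(OC(C)=O)c1
F6 | step 12 | 2-[(1R,2S)-1,2-dimethyl-3-methylidenecyclopentyl]-5-methylphenyl acetate | Cc1ccc([C@]2(C)CCC(=C)[C@@H]2C)c(OC(C)=O)c1
F7 | step 12 | (E)-alkenyl pinacol boronate | Cc1ccc([C@]2(C)CC/C(=C\B3OC(C)(C)C(C)(C)O3)[C@@H]2C)c(OC(C)=O)c1
F8 | step 12 | acetate of 21 | Cc1ccc([C@]2(C)CC/C(=C\Br)[C@@H]2C)c(OC(C)=O)c1
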